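## Retrosynthetic overview

1. Target ⇒ a C20 triene: the trans-diaxial diol of ring A comes last, by epoxidation and hydrolysis of a 1-methylcyclohexene.
2. Triene ⇒ ring B allylsilane + (4S)-p-menthadienyl cation (from (−)-limonene oxide): the CH2–ring A bond is made by SN1 allylation, trans to the isopropenyl group.
3. Allylsilane ⇒ ring B hydroxy ester; the syn-bromohydrin ⇒ α-bromoketone + a methyl nucleophile; the ester-bearing centre is set by equilibration.
4. Key step: a catalytic enantioselective α-bromination that breaks the mirror symmetry of ethyl 4-oxocyclohexanecarboxylate, itself the hydrogenation product of ethyl 4-hydroxybenzoate.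
5. Ring order: no ring is closed by cyclisation. Ring B is the former benzene ring and is finished first; ring A is the terpene ring brought in from (−)-limonene oxide and joined last.

Assumption: the enantiomer of the amine catalyst chosen for step 2 is the one that delivers bromine to give the (R)-configured C–Br centre; the sense of induction must be confirmed.

## Route

Step 1
Reactants: 1 ethyl 4-hydroxybenzoate
Product: 2 ethyl 4-oxocyclohexane-1-carboxylate
Conditions: H2 (5 bar), 5% Pd/C, cyclohexane, 120 °C, stopped after 2 equiv H2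
Reagents that add atoms: none
Why: Palladium on carbon adds two equivalents of H2 to the phenol ring and releases the ketone before it is reduced further (selective partial hydrogenation of a phenol to a cyclohexanone); the ester is inert, no stereocentre is formed, and the product is the Cs-symmetric ketone needed for the key step.

Step 2
Reactants: 2 ethyl 4-oxocyclohexane-1-carboxylate
Product: 3 ethyl (1S,3R)-3-bromo-4-oxocyclohexane-1-carboxylate (trans; Br axial and ester equatorial)
Conditions: 4,4-dibromo-2,6-di-tert-butylcyclohexa-2,5-dien-1-one (1.0 equiv), the appropriate enantiomer of trans-4,5-diphenylimidazolidine (20 mol%), PhCO2H (20 mol%), THF, −30 °C; used crude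
Reagents that add atoms: 4,4-dibromo-2,6-di-tert-butylcyclohexa-2,5-dien-1-one, CC(C)(C)C1=CC(Br)(Br)C=C(C(C)(C)C)C1=O
Why: Proposed new method: the C2-symmetric secondary amine forms an enamine with the prochiral ketone, and the bulky Br+ donor is delivered to one face along the axial trajectory (trans to the equatorial ester), so a single step breaks the mirror symmetry and fixes the C–Br centre as R (the ester-bearing centre is corrected in step 4, so only the enantioselectivity at C–Br matters); the closest known chemistry is the amine-catalysed enantioselective α-bromination of cyclohexanone with this catalyst and Br+ source, and the proline-catalysed desymmetrising α-functionalisation of 4-substituted cyclohexanones.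

Step 3
Reactants: 3 ethyl (1S,3R)-3-bromo-4-oxocyclohexane-1-carboxylate
Product: 4 ethyl (1S,3R,4S)-3-bromo-4-hydroxy-4-methylcyclohexane-1-carboxylate (OH cis to Br)
Conditions: MeMgBr (1.2 equiv), CeCl3 (1.5 equiv), THF, −78 °C; H2O work-up
Reagents that add atoms: methylmagnesium bromide, C[Mg]Br
Why: Chemoselective 1,2-addition of the weakly basic methyl organocerium reagent to the ketone (Imamoto conditions; the ester is untouched at −78 °C) under Felkin–Anh/Cornforth polar control: the nucleophile enters anti to the axial C–Br bond, so OH ends cis to Br (the classical syn-halohydrin outcome of 2-halocyclohexanones) and the carbinol centre is set as S.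

Step 4
Reactants: 4 ethyl (1S,3R,4S)-3-bromo-4-hydroxy-4-methylcyclohexane-1-carboxylate
Product: 5 ethyl (1R,3R,4S)-3-bromo-4-hydroxy-4-methylcyclohexane-1-carboxylate (ester, Br and OH all cis)
Conditions: NaOEt (0.3 equiv), EtOH, 0 °C → rt
Reagents that add atoms: none
Why: Thermodynamic epimerisation through the ester enolate (protic medium, so the short-lived enolate is reprotonated before it can displace bromide) moves CO2Et to the equatorial position of the chair that already has Br and CH3 equatorial, giving the 1R epimer in an estimated 7:1 ratio (minor epimer recycled); the cis-bromohydrin cannot close to an epoxide.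

Step 5
Reactants: 5 ethyl (1R,3R,4S)-3-bromo-4-hydroxy-4-methylcyclohexane-1-carboxylate
Product: 7 (1S,2R,4R)-2-bromo-1-methyl-4-[3-(trimethylsilyl)prop-1-en-2-yl]cyclohexan-1-ol, via bis(silylmethyl) carbinol 6 (not isolated)
Conditions: Me3SiCH2MgCl (5 equiv), CeCl3 (5 equiv), THF, −78 °C → rt; then SiO2, CH2Cl2, rt
Reagents that add atoms: (trimethylsilyl)methylmagnesium chloride, C[Si](C)(C)C[Mg]Cl
Why: Bunnelle–Narayanan allylsilane synthesis: double addition of the non-basic organocerium reagent to the ester gives the bis(β-silyl) carbinol, which loses Me3SiOH on silica (Peterson elimination) to the 2-substituted allylsilane; no stereocentre is touched and the secondary bromide and tertiary alcohol are spectators.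

Step 6
Reactants: 8 (−)-limonene 1,2-oxide (commercial cis/trans mixture from (S)-limonene; the reacting isomer is trans, (1R,2S,4S) in p-menthane numbering)
Product: 11 (1R,4S)-1-methyl-4-(prop-1-en-2-yl)cyclohex-2-en-1-ol, via hydroxy selenide 9 (not isolated), via selenoxide 10 (not isolated)
Conditions: PhSeSePh, NaBH4, EtOH, rt → 80 °C; then 30% H2O2, THF, 0 °C → rt
Reagents that add atoms: none
Why: Sharpless–Lauer epoxide-to-allylic-alcohol transposition: PhSe− opens the trans-oxide at the secondary carbon (trans-diaxial SN2), oxidation gives the selenoxide, and syn-elimination can only go away from the fully substituted carbinol carbon, so the C4 centre (S) is retained (the cis-oxide reacts far more slowly and is removed).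

Step 7
Reactants: 7 (1S,2R,4R)-2-bromo-1-methyl-4-[3-(trimethylsilyl)prop-1-en-2-yl]cyclohexan-1-ol; 11 (1R,4S)-1-methyl-4-(prop-1-en-2-yl)cyclohex-2-en-1-ol (1.3 equiv)
Product: 12 (1S,2R,4R)-2-bromo-1-methyl-4-{3-[(1S,6S)-3-methyl-6-(prop-1-en-2-yl)cyclohex-2-en-1-yl]prop-1-en-2-yl}cyclohexan-1-ol
Conditions: BF3·OEt2 (20 mol%), 4 Å molecular sieves, CH2Cl2, −40 → −10 °C
Reagents that add atoms: none
Why: BF3 ionises the tertiary allylic alcohol to the p-menthadienyl cation (the cation used in cannabidiol syntheses), which the allylsilane captures at its less hindered secondary terminus anti to the adjacent isopropenyl group (Hosomi–Sakurai-type SN1 allylation), setting the ring A side-chain carbon trans to isopropenyl while loss of silicon installs the 1,1-disubstituted linker alkene; the cis-bromohydrin has no antiperiplanar Br and does not ionise.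

Step 8
Reactants: 12 (1S,2R,4R)-2-bromo-1-methyl-4-{3-[(1S,6S)-3-methyl-6-(prop-1-en-2-yl)cyclohex-2-en-1-yl]prop-1-en-2-yl}cyclohexan-1-ol
Product: 14 (1R,2R,3R,4S)-3-{2-[(1R,3R,4S)-3-bromo-4-hydroxy-4-methylcyclohexyl]prop-2-en-1-yl}-1-methyl-4-(prop-1-en-2-yl)cyclohexane-1,2-diol, via epoxide 13 (not isolated)
Conditions: mCPBA (1.0 equiv), CH2Cl2, −20 °C; then THF–H2O, HClO4 (5 mol%), 0 °C → rt
Reagents that add atoms: 3-chloroperoxybenzoic acid (mCPBA), OOC(=O)c1cccc(Cl)c1; water, O
Why: Prilezhaev epoxidation of the only trisubstituted (most electron-rich) alkene followed by acid-catalysed trans-diaxial (Fürst–Plattner) hydrolysis: water enters at the tertiary carbon of the epoxide syn to the side chain and at the secondary carbon of the other epoxide, so both faces converge, as both limonene oxides do, on the diaxial 1R,2R diol with side chain and isopropenyl equatorial.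

## Compound list

1 | ethyl 4-hydroxybenzoate | CCOC(=O)c1ccc(O)cc1 | starting material
2 | ethyl 4-oxocyclohexane-1-carboxylate | CCOC(=O)C1CCC(=O)CC1 | intermediate
3 | ethyl (1S,3R)-3-bromo-4-oxocyclohexane-1-carboxylate | CCOC(=O)[C@H]1CCC(=O)[C@H](Br)C1 | intermediate
4 | ethyl (1S,3R,4S)-3-bromo-4-hydroxy-4-methylcyclohexane-1-carboxylate | CCOC(=O)[C@H]1CC[C@](C)(O)[C@H](Br)C1 | intermediate
5 | ethyl (1R,3R,4S)-3-bromo-4-hydroxy-4-methylcyclohexane-1-carboxylate | CCOC(=O)[C@@H]1CC[C@](C)(O)[C@H](Br)C1 | intermediate
6 | (1S,2R,4R)-2-bromo-4-[2-hydroxy-1,3-bis(trimethylsilyl)propan-2-yl]-1-methylcyclohexan-1-ol | C[Si](C)(C)CC(O)(C[Si](C)(C)C)[C@@H]1CC[C@](C)(O)[C@H](Br)C1 | intermediate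
7 | (1S,2R,4R)-2-bromo-1-methyl-4-[3-(trimethylsilyl)prop-1-en-2-yl]cyclohexan-1-ol | C=C(C[Si](C)(C)C)[C@@H]1CC[C@](C)(O)[C@H](Br)C1 | intermediate
8 | (−)-limonene 1,2-oxide, commercial cis/trans mixture; SMILES shows the reacting trans-(1R,2S,4S) isomer | C1[C@@H](C(=C)C)CC[C@@]2(C)O[C@@H]12 | starting material
9 | (1R,2R,4S)-1-methyl-2-(phenylselanyl)-4-(prop-1-en-2-yl)cyclohexan-1-ol | C1[C@@H](C(=C)C)CC[C@@](C)(O)[C@@H]1[Se]c1ccccc1 | intermediate
10 | (1R,2R,4S)-1-methyl-2-(phenylseleninyl)-4-(prop-1-en-2-yl)cyclohexan-1-ol (selenoxide of 9) | C1[C@@H](C(=C)C)CC[C@@](C)(O)[C@@H]1[Se](=O)c1ccccc1 | intermediate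
11 | (1R,4S)-1-methyl-4-(prop-1-en-2-yl)cyclohex-2-en-1-ol (OH cis to isopropenyl) | C=C(C)[C@H]1CC[C@@](C)(O)C=C1 | intermediate
12 | (1S,2R,4R)-2-bromo-1-methyl-4-{3-[(1S,6S)-3-methyl-6-(prop-1-en-2-yl)cyclohex-2-en-1-yl]prop-1-en-2-yl}cyclohexan-1-ol | C=C(C[C@@H]1[C@@H](C(=C)C)CCC(C)=C1)[C@@H]1CC[C@](C)(O)[C@H](Br)C1 | intermediate
13 | 1,2-epoxide of 12 at the ring A trisubstituted alkene, both epoxide faces; ring A centres (2R,3S) in 7-oxabicyclo[4.1.0]heptane numbering, ring B unchanged | C=C(C[C@@H]1[C@@H](C(=C)C)CCC2(C)OC12)[C@@H]1CC[C@](C)(O)[C@H](Br)C1 | intermediate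
14 | (1R,2R,3R,4S)-3-{2-[(1R,3R,4S)-3-bromo-4-hydroxy-4-methylcyclohexyl]prop-2-en-1-yl}-1-methyl-4-(prop-1-en-2-yl)cyclohexane-1,2-diol | C=C(C[C@@H]1[C@@H](C(=C)C)CC[C@@](C)(O)[C@@H]1O)[C@@H]1CC[C@](C)(O)[C@H](Br)C1 | target

## Step count and risks

Total steps: 8. Longest linear sequence: 7 (steps 1, 2, 3, 4, 5, 7, 8 from ethyl 4-hydroxybenzoate); step 6 is the one-step side branch.

**Step 2** is the most likely to fail. The desymmetrising bromination of a 4-substituted cyclohexanone is untested, and dibromination, N-alkylation of the catalyst or erosion of the C–Br centre on handling would all lower the enantiomeric purity of everything downstream. The fallback sets out from 2 and comes back at 3. Ketone 2 is deprotonated with a chiral lithium amide, LiN[(R)-CH(CH3)Ph]2 or its antipode (whichever gives the 1S series), with Me3SiCl present at −78 °C (Koga/Simpkins enantioselective deprotonation). This gives the silyl enol ether ethyl (1S)-4-[(trimethylsilyl)oxy]cyclohex-3-ene-1-carboxylate F1. N-Bromosuccinimide in THF at −78 °C then delivers bromine axially, trans to the ester, to give 3. In this variant the base sets the ester-bearing centre and relays it to C–Br by substrate control, so the trans/cis ratio of the bromination becomes the enantiomeric purity.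

**Step 7** may fail through protodesilylation of 7 by adventitious acid, proton loss from the cation to menthatrienes, or reversible O-alkylation of the free tertiary alcohol. The fallback sets out from 7 and comes back at 12. Allylsilane 7 is treated with N-bromosuccinimide (CH2Cl2, −78 °C, bromodesilylation with allyl shift) to give the allylic bromide (1S,2R,4R)-2-bromo-4-(3-bromoprop-1-en-2-yl)-1-methylcyclohexan-1-ol F2. The kinetic lithium enolate of commercial (S)-(+)-carvone (LiN(iPr)2, THF, −78 °C, 2.2 equiv to allow for the free hydroxyl) is alkylated with F2 at C6, anti to the isopropenyl group. This gives the enone (5S,6R)-6-{2-[(1R,3R,4S)-3-bromo-4-hydroxy-4-methylcyclohexyl]prop-2-en-1-yl}-2-methyl-5-(prop-1-en-2-yl)cyclohex-2-en-1-one F3. Condensation with TsNHNH2 gives the tosylhydrazone of F3, F4. Catecholborane followed by NaOAc·3H2O (Kabalka reductive 1,3-transposition) reduces C=N; loss of sulfinate and N2 through the allylic diazene moves the ring alkene into the limonene position and gives 12.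

**Step 8** carries two risks: over-epoxidation of the two 1,1-disubstituted alkenes, and Markovnikov (non-diaxial) opening of the epoxide that lies anti to the side chain, whose diaxial path needs attack at a hindered secondary carbon. The fallback sets out from 8 (and from 7 through bromide F2 as above) and comes back at 14. Both isomers of 8 are hydrolysed (dilute H2SO4, THF–H2O, 0 °C) to (1R,2R,4S)-1-methyl-4-(prop-1-en-2-yl)cyclohexane-1,2-diol F5. Its secondary alcohol is oxidised (SO3·pyridine, DMSO, Et3N) to (2R,5S)-2-hydroxy-2-methyl-5-(prop-1-en-2-yl)cyclohexan-1-one F6. The dianion of F6 (LiN(iPr)2, 2.2 equiv, THF, −78 °C) is alkylated with F2 anti to the isopropenyl group to give (2R,5S,6R)-6-{2-[(1R,3R,4S)-3-bromo-4-hydroxy-4-methylcyclohexyl]prop-2-en-1-yl}-2-hydroxy-2-methyl-5-(prop-1-en-2-yl)cyclohexan-1-one F7. Reduction with Me4NBH(OAc)3 (AcOH–MeCN, −20 °C, hydroxyl-directed Saksena–Evans-type delivery from the tertiary OH) gives the trans-diol 14. Here the tertiary carbinol centre comes from the chiral pool and no epoxide face selectivity is involved.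

Further compounds
F1 | step 2 | ethyl (1S)-4-[(trimethylsilyl)oxy]cyclohex-3-ene-1-carboxylate | CCOC(=O)[C@H]1CCC(O[Si](C)(C)C)=CC1
F2 | step 7 | (1S,2R,4R)-2-bromo-4-(3-bromoprop-1-en-2-yl)-1-methylcyclohexan-1-ol | C=C(CBr)[C@@H]1CC[C@](C)(O)[C@H](Br)C1
F3 | step 7 | (5S,6R)-6-{2-[(1R,3R,4S)-3-bromo-4-hydroxy-4-methylcyclohexyl]prop-2-en-1-yl}-2-methyl-5-(prop-1-en-2-yl)cyclohex-2-en-1-one | C=C(C[C@@H]1[C@@H](C(=C)C)CC=C(C)C1=O)[C@@H]1CC[C@](C)(O)[C@H](Br)C1
F4 | step 7 | N-tosylhydrazone of F3 | C=C(C[C@@H]1[C@@H](C(=C)C)CC=C(C)C1=NNS(=O)(=O)c1ccc(C)cc1)[C@@H]1CC[C@](C)(O)[C@H](Br)C1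
F5 | step 8 | (1R,2R,4S)-1-methyl-4-(prop-1-en-2-yl)cyclohexane-1,2-diol | C1[C@@H](C(=C)C)CC[C@@](C)(O)[C@@H]1O
F6 | step 8 | (2R,5S)-2-hydroxy-2-methyl-5-(prop-1-en-2-yl)cyclohexan-1-one | C1[C@@H](C(=C)C)CC[C@@](C)(O)C1=O
F7 | step 8 | (2R,5S,6R)-6-{2-[(1R,3R,4S)-3-bromo-4-hydroxy-4-methylcyclohexyl]prop-2-en-1-yl}-2-hydroxy-2-methyl-5-(prop-1-en-2-yl)cyclohexan-1-one | C=C(C[C@@H]1[C@@H](C(=C)C)CC[C@@](C)(O)C1=O)[C@@H]1CC[C@](C)(O)[C@H](Br)C1
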